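**Retrosynthetic overview**

1. The target is a 2,3-trans-3,4-cis flavan-3-ol (rings A, C, B) joined C4→C6' to a 2,3-trans-3,4-trans flavan-3,4-diol (rings D, F, E; primed atoms). The last operations are hydrogenolysis of six benzyl ethers and NaBH4 reduction of the ring F ketone at C4'.
2. Ring F (formed second): O1'–C2' is made by 6-endo opening of a chalcone epoxide by the ring D phenol, and the chalcone comes from a ring D acetyl group by Claisen–Schmidt condensation. That acetyl carbon is carried from the start as a nitrile next to a MOM-protected oxygen, because once ring C exists rings A and D are both resorcinol-type and a late acylation could not tell them apart.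
3. Ring C (formed first, key step): the strategy rests on the O1–C8a aryl ether bond of the upper pyran. Cutting it lets C2, C3 and C4, including the 3,4-cis pair, be fixed on an open 1,1,3-triarylpropane and carried into the ring by copper-catalysed intramolecular O-arylation of the ring A bromide.
4. Open chain: C2 comes from Felkin–Anh addition of the ring B Grignard reagent to an α-silyloxy aldehyde. C3 and C4 both come from one Sharpless epoxide of the ring A cinnamyl alcohol, opened at the benzylic carbon with inversion by the ring D aryl copper reagent, since C4 bears two aryl groups of like size and cannot steer C3.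

Key step: step 13

**Route**

Step 1
Reactants: 1 2-bromo-4-hydroxybenzaldehyde
Product: 2 4-(benzyloxy)-2-bromobenzaldehyde
Conditions: BnBr, K2CO3, DMF, rt
Reagents that add atoms: benzyl bromide BrCc1ccccc1
Why: Williamson ether synthesis on the phenoxide, which leaves the aldehyde and the aryl bromide untouched.

Step 2
Reactants: 2 4-(benzyloxy)-2-bromobenzaldehyde
Product: 3 ethyl (E)-3-[4-(benzyloxy)-2-bromophenyl]prop-2-enoate
Conditions: (EtO)2P(O)CH2CO2Et, NaH, THF, 0 °C → rt
Reagents that add atoms: triethyl phosphonoacetate CCOC(=O)CP(=O)(OCC)OCC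
Why: Horner–Wadsworth–Emmons olefination of an aryl aldehyde with a stabilised phosphonate anion, which should give the E-enoate.

Step 3
Reactants: 3 ethyl (E)-3-[4-(benzyloxy)-2-bromophenyl]prop-2-enoate
Product: 4 (E)-3-[4-(benzyloxy)-2-bromophenyl]prop-2-en-1-ol
Conditions: i-Bu2AlH (2.2 equiv), CH2Cl2, −78 °C; aq. KNaC4H4O6
Reagents that add atoms: none
Why: 1,2-reduction of the enoate by the aluminium hydride at low temperature, which spares the alkene and the aryl bromide.

Step 4
Reactants: 4 (E)-3-[4-(benzyloxy)-2-bromophenyl]prop-2-en-1-ol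
Product: 5 [(2R,3R)-3-[4-(benzyloxy)-2-bromophenyl]oxiran-2-yl]methanol
Conditions: Ti(OiPr)4 (10 mol %), D-(−)-diethyl tartrate (12 mol %), t-BuOOH, 4 Å molecular sieves, CH2Cl2, −20 °C
Reagents that add atoms: tert-butyl hydroperoxide CC(C)(C)OO
Why: Sharpless asymmetric epoxidation, in which the titanium–D-tartrate complex delivers oxygen to one face of the E-allylic alcohol and so sets both epoxide carbons (2R,3R); the ortho bromine tempers the donor effect of the para benzyloxy group on the benzylic C–O bond.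

Step 5
Reactants: 6 4-(benzyloxy)-2-hydroxybenzaldehyde
Product: 7 4-(benzyloxy)-2-hydroxy-5-iodobenzaldehyde
Conditions: NIS (1.05 equiv), CF3CO2H (cat.), MeCN, 0 °C → rt
Reagents that add atoms: N-iodosuccinimide O=C1CCC(=O)N1I
Why: Electrophilic aromatic iodination, directed para to the free hydroxyl and ortho to the benzyloxy group, at the less hindered C5 and not at C3 between the two oxygens.

Step 6
Reactants: 7 4-(benzyloxy)-2-hydroxy-5-iodobenzaldehyde
Product: 8 4-(benzyloxy)-5-iodo-2-(methoxymethoxy)benzaldehyde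
Conditions: MOMCl, i-Pr2NEt, CH2Cl2, 0 °C → rt
Reagents that add atoms: chloromethyl methyl ether COCCl
Why: O-alkylation of the phenol to its methoxymethyl acetal, which marks the oxygen that later becomes O1' of ring F.

Step 7
Reactants: 8 4-(benzyloxy)-5-iodo-2-(methoxymethoxy)benzaldehyde
Product: 9 4-(benzyloxy)-5-iodo-2-(methoxymethoxy)benzonitrile
Conditions: I2, aq. NH3, THF, rt
Reagents that add atoms: ammonia N
Why: Oxidative conversion of an aldehyde into a nitrile through the aldimine and its N-iodo derivative, under basic conditions that keep the acetal and the aryl iodide.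

Step 8
Reactants: 5 [(2R,3R)-3-[4-(benzyloxy)-2-bromophenyl]oxiran-2-yl]methanol; 9 4-(benzyloxy)-5-iodo-2-(methoxymethoxy)benzonitrile
Product: 11 (2S,3S)-3-[4-(benzyloxy)-2-bromophenyl]-3-[2-(benzyloxy)-5-cyano-4-(methoxymethoxy)phenyl]propane-1,2-diol, via arylmagnesium chloride 10 (not isolated)
Conditions: 9, i-PrMgCl·LiCl, THF, −40 °C; CuI (20 mol %); then 5 (pre-treated with MeMgCl, 1 equiv), −40 → −10 °C; aq. NH4Cl
Reagents that add atoms: none
Why: Iodine–magnesium exchange tolerates the nitrile at −40 °C, and the copper-catalysed SN2 opening of a 3-aryl-2,3-epoxy alcohol by an aryl Grignard reagent takes place at the benzylic carbon with inversion, so C4 (3S here) is set from the epoxide while the carbinol carbon (future C3) keeps the configuration from step 4.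

Step 9
Reactants: 11 (2S,3S)-3-[4-(benzyloxy)-2-bromophenyl]-3-[2-(benzyloxy)-5-cyano-4-(methoxymethoxy)phenyl]propane-1,2-diol
Product: 12 (2S,3S)-1,2-bis(tert-butyldimethylsilyl) ether of diol 11
Conditions: TBSOTf (2.5 equiv), 2,6-lutidine, CH2Cl2, −78 → 0 °C
Reagents that add atoms: tert-butyldimethylsilyl triflate CC(C)(C)[Si](C)(C)OS(=O)(=O)C(F)(F)F
Why: Silylation of both hydroxyls with the silyl triflate, which is reactive enough for the hindered secondary carbinol beside the diarylmethine.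

Step 10
Reactants: 12 (2S,3S)-1,2-bis(tert-butyldimethylsilyl) ether of diol 11
Product: 13 (2S,3S)-3-[4-(benzyloxy)-2-bromophenyl]-3-[2-(benzyloxy)-5-cyano-4-(methoxymethoxy)phenyl]-2-(tert-butyldimethylsilyloxy)propan-1-ol
Conditions: HF·pyridine, pyridine, THF, 0 °C
Reagents that add atoms: none
Why: Selective desilylation, since buffered fluoride removes the unhindered primary silyl ether much faster than the secondary one flanked by the diarylmethine.

Step 11
Reactants: 13 (2S,3S)-3-[4-(benzyloxy)-2-bromophenyl]-3-[2-(benzyloxy)-5-cyano-4-(methoxymethoxy)phenyl]-2-(tert-butyldimethylsilyloxy)propan-1-ol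
Product: 14 (2S,3S)-3-[4-(benzyloxy)-2-bromophenyl]-3-[2-(benzyloxy)-5-cyano-4-(methoxymethoxy)phenyl]-2-(tert-butyldimethylsilyloxy)propanal
Conditions: Dess–Martin periodinane, NaHCO3, CH2Cl2, 0 °C → rt; used at once
Reagents that add atoms: none
Why: Dess–Martin oxidation of the primary alcohol under buffered, non-basic conditions, which should not epimerise the α-silyloxy centre.

Step 12
Reactants: 14 (2S,3S)-3-[4-(benzyloxy)-2-bromophenyl]-3-[2-(benzyloxy)-5-cyano-4-(methoxymethoxy)phenyl]-2-(tert-butyldimethylsilyloxy)propanal; 15 4-bromo-1,2-bis(benzyloxy)benzene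
Product: 17 (1R,2S,3S)-1-[3,4-bis(benzyloxy)phenyl]-3-[4-(benzyloxy)-2-bromophenyl]-3-[2-(benzyloxy)-5-cyano-4-(methoxymethoxy)phenyl]-2-(tert-butyldimethylsilyloxy)propan-1-ol, via arylmagnesium bromide 16 (not isolated)
Conditions: 15, Mg, THF, rt; then 14, THF, −78 °C; aq. NH4Cl
Reagents that add atoms: none
Why: Grignard addition to an α-silyloxy aldehyde under polar Felkin–Anh control (non-chelating silyl ether anti to the incoming aryl group in THF), which should give the 1,2-anti carbinol (1R) that becomes the 2,3-trans pair, while the nitrile does not react at −78 °C.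

Step 13
Reactants: 17 (1R,2S,3S)-1-[3,4-bis(benzyloxy)phenyl]-3-[4-(benzyloxy)-2-bromophenyl]-3-[2-(benzyloxy)-5-cyano-4-(methoxymethoxy)phenyl]-2-(tert-butyldimethylsilyloxy)propan-1-ol
Product: 18 (2R,3S,4R)-7-(benzyloxy)-2-[3,4-bis(benzyloxy)phenyl]-4-[2-(benzyloxy)-5-cyano-4-(methoxymethoxy)phenyl]-3-(tert-butyldimethylsilyloxy)chromane (2,3-trans-3,4-cis)
Conditions: CuI (20 mol %), 3,4,7,8-tetramethyl-1,10-phenanthroline (40 mol %), Cs2CO3 (2 equiv), toluene, 110 °C, argon
Reagents that add atoms: none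
Why: Cs2CO3 turns the C2 hydroxyl into an alkoxide on the phenanthroline-bound monovalent copper, the metal inserts into the ring A C–Br bond, and reductive elimination from the trivalent aryl copper alkoxide forms O1–C8a. The closest known reaction type is the Ullmann-type copper/phenanthroline etherification of aliphatic alcohols with aryl bromides, used intramolecularly to make chromans and flavans from 3-(2-bromoaryl)propan-1-ols. Ring C closes as a six-membered ring by O-arylation, the alkoxide oxygen being joined to the arene carbon with no attack at a saturated carbon. No stereocenter is formed: C2, C3 and C4 keep the configurations set in steps 12, 4 and 8 because none of their bonds is broken, so the open-chain 2,3-anti pair becomes 2,3-trans and the 3,4 pair becomes 3,4-cis (the change of the C4 descriptor from S to R is a priority effect only). The step needs chemoselectivity only: O3 is blocked as its silyl ether so that five-membered closure cannot compete, the ring A bromide is the only aryl halide, nitrile and acetal are inert to carbonate, and exclusion of air keeps the benzylic alkoxide from being oxidised to the ketone.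

Step 14
Reactants: 18 (2R,3S,4R)-7-(benzyloxy)-2-[3,4-bis(benzyloxy)phenyl]-4-[2-(benzyloxy)-5-cyano-4-(methoxymethoxy)phenyl]-3-(tert-butyldimethylsilyloxy)chromane
Product: 20 (2R,3S,4R)-4-[5-acetyl-2-(benzyloxy)-4-(methoxymethoxy)phenyl]-7-(benzyloxy)-2-[3,4-bis(benzyloxy)phenyl]-3-(tert-butyldimethylsilyloxy)chromane, via N-lithio ketimine 19 (not isolated)
Conditions: MeLi (3 equiv), THF, −78 → 0 °C; then AcOH–H2O–THF, rt
Reagents that add atoms: methyllithium [Li]C; water O
Why: Addition of methyllithium to the aryl nitrile stops at the N-lithio ketimine, and mild aqueous acid hydrolyses it to the methyl ketone without touching the MOM or silyl ether.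

Step 15
Reactants: 20 (2R,3S,4R)-4-[5-acetyl-2-(benzyloxy)-4-(methoxymethoxy)phenyl]-7-(benzyloxy)-2-[3,4-bis(benzyloxy)phenyl]-3-(tert-butyldimethylsilyloxy)chromane; 21 3,4-bis(benzyloxy)benzaldehyde
Product: 22 (E)-1-[4-(benzyloxy)-2-(methoxymethoxy)-5-[(2R,3S,4R)-7-(benzyloxy)-2-[3,4-bis(benzyloxy)phenyl]-3-(tert-butyldimethylsilyloxy)chroman-4-yl]phenyl]-3-[3,4-bis(benzyloxy)phenyl]prop-2-en-1-one
Conditions: KOH, EtOH–THF, rt
Reagents that add atoms: none
Why: Claisen–Schmidt condensation (aldol addition then dehydration) of a 2-(methoxymethoxy)acetophenone with a non-enolisable aryl aldehyde, which should give the E-chalcone and leave the secondary alkyl silyl ether intact.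

Step 16
Reactants: 22 the E-chalcone of step 15
Product: 23 [4-(benzyloxy)-2-(methoxymethoxy)-5-[(2R,3S,4R)-7-(benzyloxy)-2-[3,4-bis(benzyloxy)phenyl]-3-(tert-butyldimethylsilyloxy)chroman-4-yl]phenyl][(2R,3S)-3-[3,4-bis(benzyloxy)phenyl]oxiran-2-yl]methanone
Conditions: poly-L-leucine, urea·H2O2, DBU, THF, rt
Reagents that add atoms: hydrogen peroxide (as its urea adduct) OO
Why: Juliá–Colonna epoxidation (conjugate addition of hydroperoxide and ring closure on the helical poly-L-leucine), which is expected to give the (αR,βS)-trans-epoxide of an E-chalcone; the enone lies far from the upper stereocenters, so the catalyst should control the face, and any minor isomer is a separable diastereomer.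

Step 17
Reactants: 23 the (αR,βS)-epoxy ketone of step 16
Product: 26 (2R,3R)-7-(benzyloxy)-2-[3,4-bis(benzyloxy)phenyl]-6-[(2R,3S,4R)-7-(benzyloxy)-2-[3,4-bis(benzyloxy)phenyl]-3-hydroxychroman-4-yl]-3-hydroxychroman-4-one, via phenol epoxy ketone 24 (not isolated), via silylated dihydroflavonol 25 (not isolated)
Conditions: 3 M aq. HCl, MeOH–THF, 50 °C, until acetal and silyl ether are both gone
Reagents that add atoms: none
Why: Acid removes the MOM group, the freed ring D phenol opens the epoxide 6-endo at the benzylic carbon with inversion (or via the benzylic cation, which leads to the same 2,3-trans isomer) so that C2' becomes R while C3' keeps its epoxide configuration, and the same methanolic acid cleaves the silyl ether.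

Step 18
Reactants: 26 the hexabenzyl dihydroflavonol of step 17
Product: 27 (2R,3R)-2-(3,4-dihydroxyphenyl)-6-[(2R,3S,4S)-2-(3,4-dihydroxyphenyl)-3,7-dihydroxychroman-4-yl]-3,7-dihydroxychroman-4-one
Conditions: H2 (1 atm), Pd(OH)2/C, THF–MeOH, rt
Reagents that add atoms: none
Why: Hydrogenolysis of the six aryl benzyl ethers is done at the ketone stage, where there is no activated C4' benzylic alcohol to lose, and the aryl ketone, the pyran C–O bonds and the interflavan C–C bond are expected to stay.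

Step 19
Reactants: 27 the free phenolic dihydroflavonol of step 18
Product: 28 (2R,3S,4R)-2-(3,4-dihydroxyphenyl)-6-[(2R,3S,4S)-2-(3,4-dihydroxyphenyl)-3,7-dihydroxychroman-4-yl]chromane-3,4,7-triol (target)
Conditions: NaBH4, EtOH, 0 °C; work-up at pH 6 (AcOH), chromatography on Sephadex LH-20
Reagents that add atoms: none
Why: Borohydride reduction of a 2,3-trans-dihydroflavonol, in which axial hydride delivery gives the equatorial C4' alcohol, so the 2,3-trans-3,4-trans diol (4'R) should form as the main isomer.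

**Compound list**

1 | 2-bromo-4-hydroxybenzaldehyde | O=Cc1ccc(O)cc1Br | starting material
2 | 4-(benzyloxy)-2-bromobenzaldehyde | O=Cc1ccc(OCc2ccccc2)cc1Br | intermediate
3 | ethyl (E)-3-[4-(benzyloxy)-2-bromophenyl]prop-2-enoate | CCOC(=O)/C=C/c1ccc(OCc2ccccc2)cc1Br | intermediate
4 | (E)-3-[4-(benzyloxy)-2-bromophenyl]prop-2-en-1-ol | OC/C=C/c1ccc(OCc2ccccc2)cc1Br | intermediate
5 | [(2R,3R)-3-[4-(benzyloxy)-2-bromophenyl]oxiran-2-yl]methanol | OC[C@@H](O1)[C@H]1c2ccc(OCc3ccccc3)cc2Br | intermediate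
6 | 4-(benzyloxy)-2-hydroxybenzaldehyde | O=Cc1ccc(OCc2ccccc2)cc1O | starting material
7 | 4-(benzyloxy)-2-hydroxy-5-iodobenzaldehyde | O=Cc1cc(I)c(OCc2ccccc2)cc1O | intermediate
8 | 4-(benzyloxy)-5-iodo-2-(methoxymethoxy)benzaldehyde | COCOc1cc(OCc2ccccc2)c(I)cc1C=O | intermediate
9 | 4-(benzyloxy)-5-iodo-2-(methoxymethoxy)benzonitrile | COCOc1cc(OCc2ccccc2)c(I)cc1C#N | intermediate
10 | [2-(benzyloxy)-5-cyano-4-(methoxymethoxy)phenyl]magnesium chloride (not isolated) | COCOc1cc(OCc2ccccc2)c([Mg]Cl)cc1C#N | intermediate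
11 | (2S,3S)-3-[4-(benzyloxy)-2-bromophenyl]-3-[2-(benzyloxy)-5-cyano-4-(methoxymethoxy)phenyl]propane-1,2-diol | OC[C@@H](O)[C@H](c1ccc(OCc2ccccc2)cc1Br)c1cc(C#N)c(OCOC)cc1OCc1ccccc1 | intermediate
12 | (2S,3S)-1,2-bis(tert-butyldimethylsilyl) ether of 11 | CC(C)(C)[Si](C)(C)OC[C@@H](O[Si](C)(C)C(C)(C)C)[C@H](c1ccc(OCc2ccccc2)cc1Br)c1cc(C#N)c(OCOC)cc1OCc1ccccc1 | intermediate
13 | (2S,3S)-3-[4-(benzyloxy)-2-bromophenyl]-3-[2-(benzyloxy)-5-cyano-4-(methoxymethoxy)phenyl]-2-(tert-butyldimethylsilyloxy)propan-1-ol | OC[C@@H](O[Si](C)(C)C(C)(C)C)[C@H](c1ccc(OCc2ccccc2)cc1Br)c1cc(C#N)c(OCOC)cc1OCc1ccccc1 | intermediate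
14 | (2S,3S)-3-[4-(benzyloxy)-2-bromophenyl]-3-[2-(benzyloxy)-5-cyano-4-(methoxymethoxy)phenyl]-2-(tert-butyldimethylsilyloxy)propanal | O=C[C@@H](O[Si](C)(C)C(C)(C)C)[C@H](c1ccc(OCc2ccccc2)cc1Br)c1cc(C#N)c(OCOC)cc1OCc1ccccc1 | intermediate
15 | 4-bromo-1,2-bis(benzyloxy)benzene | Brc1ccc(OCc2ccccc2)c(OCc2ccccc2)c1 | starting material
16 | [3,4-bis(benzyloxy)phenyl]magnesium bromide (not isolated) | Br[Mg]c1ccc(OCc2ccccc2)c(OCc2ccccc2)c1 | intermediate
17 | (1R,2S,3S)-1-[3,4-bis(benzyloxy)phenyl]-3-[4-(benzyloxy)-2-bromophenyl]-3-[2-(benzyloxy)-5-cyano-4-(methoxymethoxy)phenyl]-2-(tert-butyldimethylsilyloxy)propan-1-ol (key-step precursor) | O[C@H](c1ccc(OCc2ccccc2)c(OCc2ccccc2)c1)[C@@H](O[Si](C)(C)C(C)(C)C)[C@H](c1ccc(OCc2ccccc2)cc1Br)c1cc(C#N)c(OCOC)cc1OCc1ccccc1 | intermediate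
18 | (2R,3S,4R)-7-(benzyloxy)-2-[3,4-bis(benzyloxy)phenyl]-4-[2-(benzyloxy)-5-cyano-4-(methoxymethoxy)phenyl]-3-(tert-butyldimethylsilyloxy)chromane (key-step product) | c1ccccc1COc1ccc2c(c1)O[C@H](c1ccc(OCc3ccccc3)c(OCc3ccccc3)c1)[C@@H](O[Si](C)(C)C(C)(C)C)[C@H]2c1cc(C#N)c(OCOC)cc1OCc1ccccc1 | intermediate
19 | N-lithio ketimine of 20 (not isolated) | c1ccccc1COc1ccc2c(c1)O[C@H](c1ccc(OCc3ccccc3)c(OCc3ccccc3)c1)[C@@H](O[Si](C)(C)C(C)(C)C)[C@H]2c1cc(C(C)=N[Li])c(OCOC)cc1OCc1ccccc1 | intermediate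
20 | (2R,3S,4R)-4-[5-acetyl-2-(benzyloxy)-4-(methoxymethoxy)phenyl]-7-(benzyloxy)-2-[3,4-bis(benzyloxy)phenyl]-3-(tert-butyldimethylsilyloxy)chromane | c1ccccc1COc1ccc2c(c1)O[C@H](c1ccc(OCc3ccccc3)c(OCc3ccccc3)c1)[C@@H](O[Si](C)(C)C(C)(C)C)[C@H]2c1cc(C(C)=O)c(OCOC)cc1OCc1ccccc1 | intermediate
21 | 3,4-bis(benzyloxy)benzaldehyde | O=Cc1ccc(OCc2ccccc2)c(OCc2ccccc2)c1 | starting material
22 | (E)-chalcone: ring D of 20 carrying at C5 the (E)-3-[3,4-bis(benzyloxy)phenyl]prop-2-enoyl group | c1ccccc1COc1ccc2c(c1)O[C@H](c1ccc(OCc3ccccc3)c(OCc3ccccc3)c1)[C@@H](O[Si](C)(C)C(C)(C)C)[C@H]2c1cc(C(=O)/C=C/c3ccc(OCc4ccccc4)c(OCc4ccccc4)c3)c(OCOC)cc1OCc1ccccc1 | intermediate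
23 | (αR,βS)-trans-epoxide of 22, the [(2R,3S)-3-[3,4-bis(benzyloxy)phenyl]oxiran-2-yl] aryl ketone | c1ccccc1COc1ccc2c(c1)O[C@H](c1ccc(OCc3ccccc3)c(OCc3ccccc3)c1)[C@@H](O[Si](C)(C)C(C)(C)C)[C@H]2c1cc(C(=O)[C@@H]3O[C@H]3c3ccc(OCc4ccccc4)c(OCc4ccccc4)c3)c(OCOC)cc1OCc1ccccc1 | intermediate
24 | phenol epoxy ketone, 23 without the MOM group (not isolated) | c1ccccc1COc1ccc2c(c1)O[C@H](c1ccc(OCc3ccccc3)c(OCc3ccccc3)c1)[C@@H](O[Si](C)(C)C(C)(C)C)[C@H]2c1cc(C(=O)[C@@H]3O[C@H]3c3ccc(OCc4ccccc4)c(OCc4ccccc4)c3)c(O)cc1OCc1ccccc1 | intermediate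
25 | (2R,3R)-7-(benzyloxy)-2-[3,4-bis(benzyloxy)phenyl]-6-[(2R,3S,4R)-7-(benzyloxy)-2-[3,4-bis(benzyloxy)phenyl]-3-(tert-butyldimethylsilyloxy)chroman-4-yl]-3-hydroxychroman-4-one (not isolated) | c1ccccc1COc1ccc2c(c1)O[C@H](c1ccc(OCc3ccccc3)c(OCc3ccccc3)c1)[C@@H](O[Si](C)(C)C(C)(C)C)[C@H]2c1cc2c(cc1OCc1ccccc1)O[C@H](c1ccc(OCc3ccccc3)c(OCc3ccccc3)c1)[C@@H](O)C2=O | intermediate
26 | (2R,3R)-7-(benzyloxy)-2-[3,4-bis(benzyloxy)phenyl]-6-[(2R,3S,4R)-7-(benzyloxy)-2-[3,4-bis(benzyloxy)phenyl]-3-hydroxychroman-4-yl]-3-hydroxychroman-4-one | c1ccccc1COc1ccc2c(c1)O[C@H](c1ccc(OCc3ccccc3)c(OCc3ccccc3)c1)[C@@H](O)[C@H]2c1cc2c(cc1OCc1ccccc1)O[C@H](c1ccc(OCc3ccccc3)c(OCc3ccccc3)c1)[C@@H](O)C2=O | intermediate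
27 | (2R,3R)-2-(3,4-dihydroxyphenyl)-6-[(2R,3S,4S)-2-(3,4-dihydroxyphenyl)-3,7-dihydroxychroman-4-yl]-3,7-dihydroxychroman-4-one | Oc1ccc2c(c1)O[C@H](c1ccc(O)c(O)c1)[C@@H](O)[C@H]2c1cc2c(cc1O)O[C@H](c1ccc(O)c(O)c1)[C@@H](O)C2=O | intermediate
28 | (2R,3S,4R)-2-(3,4-dihydroxyphenyl)-6-[(2R,3S,4S)-2-(3,4-dihydroxyphenyl)-3,7-dihydroxychroman-4-yl]chromane-3,4,7-triol | Oc1ccc2c(c1)O[C@H](c1ccc(O)c(O)c1)[C@@H](O)[C@H]2c1cc2c(cc1O)O[C@H](c1ccc(O)c(O)c1)[C@@H](O)[C@@H]2O | target

**Step count and risk**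

Total steps: 19. Longest linear sequence: 16 steps (steps 1–4 and 8–19, from compound 1); the ring D branch (steps 5–7) joins at step 8.

The three steps most likely to fail:

Step 13 (key step). Reductive elimination of the aryl ether from a hindered secondary alkoxide may be slow, so that protodebromination takes over. The silyl group may also migrate from O3 to the C2 alkoxide, after which the freed O3 alkoxide would close a five-membered ring. The fallback closes the same ring from the other side under acid, where no alkoxide exists. It sets out from 17: borylation of the aryl bromide (B2pin2, PdCl2(dppf), KOAc, dioxane, 85 °C) should give the pinacol boronate F1, and oxidation (NaBO3·4H2O, THF–H2O, rt) the phenol F2. Catalytic camphorsulfonic acid in CH2Cl2 at 0 °C should then ionise the 3,4-bis(benzyloxy)benzylic carbinol, and capture of the cation by the phenol forms O1–C2. The 2,3-trans isomer is expected to dominate, because the C2 aryl and the C3 silyloxy groups avoid each other, and the cis isomer would be removed by chromatography. The fallback comes back to the route at 18.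

Step 8. The aryl copper reagent may attack the epoxide at C2 instead of the hindered benzylic carbon. Magnesium halide may also open or ionise the benzylic C–O bond, which would cost the clean inversion at C4. The fallback builds C3 and C4 on an Evans auxiliary and sets out from 9. A Heck reaction with (S)-3-acryloyl-4-benzyloxazolidin-2-one (Pd(OAc)2, Et3N, MeCN, 80 °C) should give the N-enoyl imide F3. 4-(Benzyloxy)-2-bromo-1-iodobenzene F4 (from commercial 3-bromo-4-iodophenol and benzyl bromide) is converted with i-PrMgCl·LiCl at −40 °C into the arylmagnesium chloride F5. With CuBr·SMe2 in THF at −40 → −15 °C, F5 adds to F3 on the face away from the auxiliary benzyl group and should give the 3,3-diaryl imide F6. Hydroxylation of its sodium enolate (NaN(SiMe3)2, THF, −78 °C; 2-(phenylsulfonyl)-3-phenyloxaziridine) gives the (2S)-α-hydroxy imide F7, TBSOTf with 2,6-lutidine the silyl ether F8, and LiBH4 (THF–MeOH, 0 °C) removes the auxiliary. The fallback comes back to the route at 13.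

Step 17. In methanolic HCl the epoxide may be opened by chloride or methanol, or may rearrange by an aryl shift, before the phenol closes ring F. The fallback separates opening from ring closure and sets out from 23. Phenylmethanethiol with SnCl4 (CH2Cl2, −20 °C) should open the epoxide at the benzylic carbon and remove the MOM group, giving the α-hydroxy-β-(benzylsulfanyl) ketone with free phenol F9; the configuration at its sulfur-bearing carbon does not matter, since it ionises next. AgBF4 (CH2Cl2, 0 °C) then pulls off the sulfide, and the phenol closes the 2,3-trans ring to give 25, which is isolated here. HF·pyridine (THF, 0 °C → rt) removes the silyl ether, and the fallback comes back to the route at 26.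

Further compounds
F1 | step 13 | pinacol boronate of 17 (Bpin in place of Br on ring A) | O[C@H](c1ccc(OCc2ccccc2)c(OCc2ccccc2)c1)[C@@H](O[Si](C)(C)C(C)(C)C)[C@H](c1ccc(OCc2ccccc2)cc1B1OC(C)(C)C(C)(C)O1)c1cc(C#N)c(OCOC)cc1OCc1ccccc1
F2 | step 13 | phenol from 17 (OH in place of Br on ring A) | O[C@H](c1ccc(OCc2ccccc2)c(OCc2ccccc2)c1)[C@@H](O[Si](C)(C)C(C)(C)C)[C@H](c1ccc(OCc2ccccc2)cc1O)c1cc(C#N)c(OCOC)cc1OCc1ccccc1
F3 | step 8 | (S)-4-benzyl-3-[(E)-3-[2-(benzyloxy)-5-cyano-4-(methoxymethoxy)phenyl]prop-2-enoyl]oxazolidin-2-one | O=C(/C=C/c1cc(C#N)c(OCOC)cc1OCc1ccccc1)N1[C@@H](Cc2ccccc2)COC1=O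
F4 | step 8 | 4-(benzyloxy)-2-bromo-1-iodobenzene | Ic1ccc(OCc2ccccc2)cc1Br
F5 | step 8 | [4-(benzyloxy)-2-bromophenyl]magnesium chloride | Cl[Mg]c1ccc(OCc2ccccc2)cc1Br
F6 | step 8 | (S)-4-benzyl-3-[(3S)-3-[4-(benzyloxy)-2-bromophenyl]-3-[2-(benzyloxy)-5-cyano-4-(methoxymethoxy)phenyl]propanoyl]oxazolidin-2-one | O=C(C[C@H](c1ccc(OCc2ccccc2)cc1Br)c1cc(C#N)c(OCOC)cc1OCc1ccccc1)N1[C@@H](Cc2ccccc2)COC1=O
F7 | step 8 | (2S,3S)-2-hydroxy derivative of F6 | O=C([C@@H](O)[C@H](c1ccc(OCc2ccccc2)cc1Br)c1cc(C#N)c(OCOC)cc1OCc1ccccc1)N1[C@@H](Cc2ccccc2)COC1=O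
F8 | step 8 | (2S,3S)-2-(tert-butyldimethylsilyloxy) derivative of F6 | O=C([C@@H](O[Si](C)(C)C(C)(C)C)[C@H](c1ccc(OCc2ccccc2)cc1Br)c1cc(C#N)c(OCOC)cc1OCc1ccccc1)N1[C@@H](Cc2ccccc2)COC1=O
F9 | step 17 | α-hydroxy-β-(benzylsulfanyl) ketone with free ring D phenol, from 23 | c1ccccc1COc1ccc2c(c1)O[C@H](c1ccc(OCc3ccccc3)c(OCc3ccccc3)c1)[C@@H](O[Si](C)(C)C(C)(C)C)[C@H]2c1cc(C(=O)[C@H](O)C(SCc3ccccc3)c3ccc(OCc4ccccc4)c(OCc4ccccc4)c3)c(O)cc1OCc1ccccc1
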